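## Structural features

The target is a trans-fused bicyclo[5.3.0]decane (hydroazulene) sesquiterpene alcohol whose C1 oxygen is acylated by isovanillic acid (3-hydroxy-4-methoxybenzoic acid). The seven-membered ring is numbered C1 (ester CH), C2, C3 (methyl carbinol), C4, C5, C6, C10 (CH–isopropyl); the five-membered ring is C5, C6, C7, C8 (C–CH3), C9, with a trisubstituted epoxide across C8–C9. With the seven-membered ring drawn flat and C1→C2→C3→C4→C5→C6→C10 running clockwise, the C1 oxygen, the C3 hydroxyl, the C10 isopropyl group, the C5–C9 bond and the epoxide oxygen lie below the plane (α). The C3 methyl, the C6–C7 bond and the C8 methyl lie above it (β); in this numbering the configuration is 1R,3R,5S,6R,8R,9S,10S. Six stereocentres (C1, C10, C6, C5, C9, C8) are contiguous, and C3 is cis-1,3 to both the C1 oxygen and the C5 arm. Fragile groups are the acid-labile epoxide, the tertiary alcohol, the free phenol and the aryl ester, which sits on a hindered position cis to isopropyl and cis-1,3 to the C3 hydroxyl (acyl shift under base). The real difficulty is the contiguous array around the ring fusion, with the epoxide oxygen on the face of the neighbouring C5–C4 bond and the ester cis to isopropyl. The key step exploits the fact that the C8–C9 epoxide lies inside the five-membered ring next to the fusion carbon C5: C9 can be a sulfonium ylide carbon on a one-carbon arm at C5 and C8 the carbonyl of an acetonyl arm at C6, so the cyclopentane and the oxirane form together from a monocyclic cycloheptane.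

## Logic of the disconnections

33 to 32. The two O–Si bonds (phenol and C3 hydroxyl) are cut. Both hydroxyls must be masked while base and electrophiles are used, and one fluoride step removes both masks. The forward step has to spare the epoxide and the ester, so buffered fluoride is required.

32 to 29 (key). The C8–C9 bond and the C9–O bond are cut. Both end at C9, so one ylide carbon can make them in sequence. This removes a ring, the oxirane and two stereocentres and leaves a monocyclic cycloheptane with two trans arms. The forward step needs ylide formation to beat enolisation and the sulfur to sit anti to the C5–C4 bond. A free C3 hydroxyl in the sulfonium salt would be a design fault: its alkoxide is cis-1,3 to the C9 arm (ether formation) and to the ester (acyl shift) and would consume base. 29 therefore carries a silyl ether at C3, and triflate as a spectator counter-ion.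

29 to 28. The C8=O bond is traced back to a C8=CH2 alkene. A ketone could not pass through the organometallic, silylation and triflation steps, whereas the alkene is inert to all of them. The forward cleavage must tolerate the sulfonium group and the arene and must avoid nucleophilic reductants.

28 to 26. The C9–S bond is cut to a primary alcohol. The alcohol is the natural product of the earlier C–Si oxidation and is activated only when everything else is in place. The demand is an SN2 reaction of a weak sulfur nucleophile at a β-branched primary carbon without participation of neighbouring oxygen or the alkene.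

26 to 24 (by way of 25). One O–Si bond is formed at C3 and one is removed at C9 in the backward sense. This ordering lets the tertiary hydroxyl be masked while the primary one is still protected. The forward steps rely on the rate difference between primary and tertiary silyl ethers.

24 to 19 and 22. The C1 O–acyl bond is cut, which makes the route convergent. 22 comes from 20 by silylation (via 21). The forward acylation must take a hindered secondary hydroxyl in the presence of a tertiary one.

19 to 17 (by way of 18). The primary O–Si bond and the C3–CH3 bond are cut, which returns C3 to a ketone and removes a stereocentre. The methyl group must enter from the β face.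

17 to 15 (by way of 16). The C5–C9 bond is cut, with the C9 oxygen traced to a C–Si bond. This gives a cyclohept-2-enone whose β-carbon is C5. The forward addition must occur anti to the C6 substituent, and the silane must be oxidised before any reagent that attacks alkoxysilanes is used.

15 to 13 (by way of 14). Oxidation levels at C1 and C3 are exchanged: the C3 carbonyl comes from an allylic carbinol and the C1 carbinol from a ketone. An aldol that created C1 in an open chain would rely on a weak bias between two branched α-substituents. A hydride addition to a ring ketone flanked by the isopropyl-bearing carbon is controlled by that group. The cost is two redox steps; the gain is a defined C1 and no protecting group on it.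

13 to 12. The C4=C5 bond is cut (metathesis), opening the seven-membered ring to an acyclic triene. The forward closure must ignore the 1,1-disubstituted alkene.

12 to 10 and 11. The C2–C3 bond is cut (aldol), giving a methyl ketone and a three-carbon enal. The enolate must form at the methyl group and add 1,2.

10 to 9. The C1–C2 bond (the methyl of the ketone) is cut, giving a carboxylic acid. The ketone must be released only on work-up so that C10 is not epimerised.

9 to 6 (via 7 and 8). The C10–C6 bond is cut (sigmatropic shift). Two adjacent stereocentres are traded for one carbinol centre and two defined double-bond geometries. The forward step needs a defined ketene acetal geometry and a chair transition state.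

6 to 4 and 5, then 4 to 3, then 3 to 1 and 2. The ester C–O bond, the E-alkene (from an alkyne) and the C(sp)–CH2 bond are cut in turn. This ends at a commercial chiral alkynol, an allylic chloride and an acid chloride.

## Other disconnections considered

Alternative 1: The C1–C10 bond of the seven-membered ring is cut, leading back to cyclopentanone aldehyde A2, which has a 2-methylprop-1-enyl group on C6 and the C4–C3–C2–C1 aldehyde chain on C5. In the forward step Me2AlCl activates the aldehyde, C10 attacks C1 and an allylic methyl hydrogen moves to oxygen, giving hydroazulenone A1 with a C1 hydroxyl and a C10 isopropenyl group.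
- In favour: the carbonyl-ene closure is an established reaction type, so on precedent this alternative is the better. It creates C1 and C10 together, and the trans ring fusion can be set on a simple cyclopentanone.
- Against: a seven-membered ene closure lacks the entropic help of the six-membered case, and the C9 ketone competes for the Lewis acid. The chair-like transition state places hydroxyl and isopropenyl trans, so A1 has the C1 configuration opposite to that of the target ester, and the ester would have to be introduced with inversion at a hindered centre. The isopropenyl group must be hydrogenated, and the C8 methyl and the epoxide are still missing.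
- Comparison: on structure the chosen plan is better, because it makes the most fragile group last. On mechanism the concerted ene step is cleaner than an ylide route with competing acid–base paths, so the alternative is better there. On step economy the two are comparable before the key step, but the alternative needs several steps after it against one.

Alternative 2: The C5–C4 and C5–C6 bonds are cut, leading back to aryl diazoketone A4. In the forward step a dirhodium tetracarboxylate such as Rh2(OAc)4 generates a carbene that adds to the arene bond between the chain-bearing carbon and its unsubstituted ortho carbon; the norcaradiene opens to azulenone A3.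
- In favour: the whole carbon skeleton, including the C8 methyl, comes from an aromatic compound in one catalytic step of a known type. On front-end step economy and on precedent this alternative is the better.
- Against: the arene needs its chain ortho to isopropyl and meta to methoxy, which is not where electrophilic substitution goes. A3 is a flat triene with only C5 and C8 defined. C1, C3, C6 and C10 would have to be created by reductions and a hydration without directing groups, including a trans relationship across a tetrasubstituted C6=C10 alkene. The epoxide still has to be made from the C9 ketone.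
- Comparison: the alternative reaches the bicyclic core faster. The chosen plan gives every stereocentre its own control element and is better on stereocontrol and on the number of steps after the key step.

Alternative 3: The C9–C5 bond is cut, leading back to cycloheptenone aldehyde A6. In the forward step a triazolium-derived carbene converts the aldehyde into an acyl anion equivalent, which adds to C5 of the enone to give dione A5.
- In favour: it shares the cycloheptenone logic of the chosen route, so the two are equal on the early steps. It is catalytic, forms the five-membered ring with C9 already oxygenated, and belongs to a known reaction type, so on precedent it is the better.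
- Against: the acyl anion is delivered from the C6 arm to the same face of C5, so a cis ring fusion is expected kinetically. The trans-fused A5 would depend on epimerisation at C5, α to the new ketone, and that equilibrium is not secure. The C8 centre is also α to a ketone, and a hindered aliphatic aldehyde is a poor donor. Afterwards two ketones must be told apart, and the C9 ketone must be turned into a C8=C9 alkene and epoxidised face-selectively.
- Comparison: on mechanism the alternative is at least equal. On structure and step economy the chosen plan is better, because its key step delivers the epoxide itself with the ring fusion already fixed.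

Key step: step 19

Remark: ring compounds are described with the labels C1–C10 and the α/β convention of the first section. The key-step substrate carries the C3 hydroxyl as a triethylsilyl ether and triflate as counter-ion; both are spectator changes.

Step 1
Reactants: 1 (2S)-but-3-yn-2-ol; 2 3-chloro-2-methylprop-1-ene
Product: 3 (2S)-6-methylhept-6-en-3-yn-2-ol
Conditions: CuI (10 mol%), Bu4NI (10 mol%), K2CO3, DMF, rt
Reagents that add atoms: none
Why: Copper-catalysed coupling of a terminal alkyne with an allylic halide; the carbinol centre is untouched and the free hydroxyl is tolerated under carbonate.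

Step 2
Reactants: 3 (2S)-6-methylhept-6-en-3-yn-2-ol
Product: 4 (2S,3E)-6-methylhepta-3,6-dien-2-ol
Conditions: NaAlH2(OCH2CH2OMe)2, THF, 0 °C → rt; aq. potassium sodium tartrate
Reagents that add atoms: none
Why: Hydroxyl-directed trans-hydroalumination of a propargylic alcohol should give only the E-allylic alcohol; the isolated 1,1-disubstituted alkene is not reduced.

Step 3
Reactants: 4 (2S,3E)-6-methylhepta-3,6-dien-2-ol; 5 3-methylbutanoyl chloride
Product: 6 (2S,3E)-6-methylhepta-3,6-dien-2-yl 3-methylbutanoate
Conditions: pyridine, DMAP (cat.), CH2Cl2, 0 °C → rt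
Reagents that add atoms: none
Why: Standard acylation of a secondary alcohol with an acid chloride; no stereocentre is involved.

Step 4
Reactants: 6 (2S,3E)-6-methylhepta-3,6-dien-2-yl 3-methylbutanoate
Product: 9 (2S,3R,4E)-3-(2-methylprop-2-en-1-yl)-2-(propan-2-yl)hex-4-enoic acid, via silyl ketene acetal 7 (not isolated), via trimethylsilyl ester 8 (not isolated)
Conditions: LiN(iPr)2, THF/DMPU (4:1), −78 °C; Me3SiCl; −78 °C → 40 °C; 1 M HCl
Reagents that add atoms: none
Why: Ireland–Claisen rearrangement: enolisation with DMPU should give ketene acetal 7 with isopropyl cis to the silyloxy group. The chair transition state with the carbinol methyl equatorial transfers the S centre to C6, and the ketene acetal geometry fixes C10, giving the isomer with the isopropyl and methylallyl groups syn along the chain. The silyl ester 8 is hydrolysed on work-up.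

Step 5
Reactants: 9 (2S,3R,4E)-3-(2-methylprop-2-en-1-yl)-2-(propan-2-yl)hex-4-enoic acid
Product: 10 (3S,4R,5E)-4-(2-methylprop-2-en-1-yl)-3-(propan-2-yl)hept-5-en-2-one
Conditions: MeLi (2.2 equiv), Et2O, 0 °C → rt; inverse quench into cold aq. NH4Cl
Reagents that add atoms: methyllithium, C[Li]
Why: Addition of methyllithium to the lithium carboxylate gives a stable gem-dialkoxide that releases the methyl ketone only on hydrolysis, so over-addition and epimerisation at C10 are avoided.

Step 6
Reactants: 10 (3S,4R,5E)-4-(2-methylprop-2-en-1-yl)-3-(propan-2-yl)hept-5-en-2-one; 11 prop-2-enal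
Product: 12 (6S,7R,8E)-3-hydroxy-7-(2-methylprop-2-en-1-yl)-6-(propan-2-yl)deca-1,8-dien-5-one (both C3 epimers)
Conditions: LiN(iPr)2, THF, −78 °C; 11, −78 °C; AcOH quench
Reagents that add atoms: none
Why: Kinetic deprotonation at the methyl group (the other α-carbon is tertiary and hindered) and 1,2-addition of the lithium enolate to the enal (aldol reaction). The new carbinol configuration is irrelevant because this carbon becomes the C3 ketone in step 9.

Step 7
Reactants: 12 (6S,7R,8E)-3-hydroxy-7-(2-methylprop-2-en-1-yl)-6-(propan-2-yl)deca-1,8-dien-5-one
Product: 13 cyclohept-4-enone (C1 ketone; C3 hydroxyl as both epimers; C6 β-2-methylallyl; C10 α-isopropyl)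
Conditions: second-generation Grubbs catalyst [RuCl2(=CHPh)(PCy3)(H2IMes)] (5 mol%), CH2Cl2 (5 mM), 40 °C
Reagents that add atoms: none
Why: Ring-closing metathesis between the vinyl carbinol and the propenyl group closes the seven-membered ring at C4=C5 with loss of propene. The 1,1-disubstituted alkene could only give a four- or eight-membered ring and should not take part.

Step 8
Reactants: 13 cyclohept-4-enone (C1 ketone; C3 hydroxyl as both epimers; C6 β-2-methylallyl; C10 α-isopropyl)
Product: 14 cyclohept-4-ene-1,3-diol (C1 α-OH; C3 hydroxyl as both epimers; C6 β-2-methylallyl; C10 α-isopropyl)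
Conditions: LiBH(s-Bu)3, THF, −78 °C; then NaOH, H2O2
Reagents that add atoms: none
Why: Substrate-controlled reduction with a bulky trialkylborohydride: hydride should approach C1 from the β face, anti to the adjacent C10 isopropyl group. This places the new hydroxyl α and cis to isopropyl, as in the reduction of 2-alkylcycloalkanones to cis alcohols.

Step 9
Reactants: 14 cyclohept-4-ene-1,3-diol (C1 α-OH; C3 hydroxyl as both epimers; C6 β-2-methylallyl; C10 α-isopropyl)
Product: 15 hydroxy enone (C1 α-OH; C3 ketone; C4=C5; C6 β-2-methylallyl; C10 α-isopropyl)
Conditions: MnO2 (20 equiv), CH2Cl2, rt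
Reagents that add atoms: none
Why: Manganese dioxide oxidises the allylic C3 carbinol and leaves the saturated C1 carbinol alone, so both C3 epimers converge on one enone.

Step 10
Reactants: 15 hydroxy enone (C1 α-OH; C3 ketone; C4=C5; C6 β-2-methylallyl; C10 α-isopropyl)
Product: 17 dihydroxy ketone (C1 α-OH; C3 ketone; C5 α-CH2OH; C6 β-2-methylallyl; C10 α-isopropyl), via alkoxysilane adduct 16 (not isolated)
Conditions: (iPrO)Me2SiCH2MgCl (3 equiv, from (iPrO)Me2SiCH2Cl and Mg), CuI (15 mol%), THF, −78 → −30 °C; aq. NH4Cl; crude in THF/MeOH, KF, KHCO3, 30% H2O2, rt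
Reagents that add atoms: (isopropoxydimethylsilyl)methylmagnesium chloride, CC(C)O[Si](C)(C)C[Mg]Cl; hydrogen peroxide, OO
Why: Copper-catalysed conjugate addition of the silylmethyl Grignard reagent (a hydroxymethyl anion equivalent) should occur at C5 on the α face, anti to the neighbouring C6 substituent. Tamao oxidation then converts the C–Si bond into the primary alcohol before any reagent that attacks alkoxysilanes is used.

Step 11
Reactants: 17 dihydroxy ketone (C1 α-OH; C3 ketone; C5 α-CH2OH; C6 β-2-methylallyl; C10 α-isopropyl)
Product: 18 triol (C1 α-OH; C3 α-OH and β-CH3; C5 α-CH2OH; C6 β-2-methylallyl; C10 α-isopropyl)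
Conditions: MeMgBr (5 equiv), CeCl3, THF, −78 → −20 °C
Reagents that add atoms: methylmagnesium bromide, C[Mg]Br
Why: Cerium-mediated 1,2-addition suppresses enolisation. The pseudo-axial C1 alkoxide on the α face shields that side and can chelate the carbonyl, so methyl should enter from the β face and give the C3 hydroxyl α, cis to the C1 oxygen.

Step 12
Reactants: 18 triol (C1 α-OH; C3 α-OH and β-CH3; C5 α-CH2OH; C6 β-2-methylallyl; C10 α-isopropyl)
Product: 19 C9 triethylsilyl ether of the triol (C1 and C3 hydroxyls free)
Conditions: Et3SiCl (1.05 equiv), imidazole, CH2Cl2, −20 → 0 °C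
Reagents that add atoms: chlorotriethylsilane, CC[Si](Cl)(CC)CC
Why: Selective silylation of the primary hydroxyl over the hindered secondary and the tertiary hydroxyl at low temperature.

Step 13
Reactants: 20 3-hydroxy-4-methoxybenzoic acid
Product: 22 3-[(tert-butyldimethylsilyl)oxy]-4-methoxybenzoic acid, via bis-silylated acid 21 (not isolated)
Conditions: t-BuMe2SiCl (2.5 equiv), imidazole, DMF, rt; then AcOH/THF/H2O, rt
Reagents that add atoms: tert-butylchlorodimethylsilane, CC(C)(C)[Si](C)(C)Cl
Why: Exhaustive silylation followed by selective hydrolysis of the labile silyl ester leaves the phenolic silyl ether, which is stable to mild acid.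

Step 14
Reactants: 19 C9 triethylsilyl ether of the triol (C1 and C3 hydroxyls free); 22 3-[(tert-butyldimethylsilyl)oxy]-4-methoxybenzoic acid
Product: 24 C1 ester (C1 α-aroyloxy; C3 α-OH; C5 α-CH2OSiEt3; C6 β-2-methylallyl; C10 α-isopropyl), via acid chloride 23 (not isolated)
Conditions: 22, (COCl)2, DMF (cat.), CH2Cl2, 0 °C → rt, evaporate; then 19, Et3N, DMAP, CH2Cl2, 0 → 40 °C
Reagents that add atoms: none
Why: Acylation of the secondary C1 hydroxyl by the acid chloride under DMAP catalysis; the tertiary C3 hydroxyl does not compete and no stereocentre changes.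

Step 15
Reactants: 24 C1 ester (C1 α-aroyloxy; C3 α-OH; C5 α-CH2OSiEt3; C6 β-2-methylallyl; C10 α-isopropyl)
Product: 25 bis(triethylsilyl) ether (C3 α-OSiEt3; C5 α-CH2OSiEt3)
Conditions: Et3SiOTf, 2,6-lutidine, CH2Cl2, −78 → 0 °C
Reagents that add atoms: triethylsilyl trifluoromethanesulfonate, CC[Si](CC)(CC)OS(=O)(=O)C(F)(F)F
Why: A silyl triflate with a hindered pyridine base silylates the tertiary hydroxyl; masking it removes the nucleophile that could later attack C9 or the ester.

Step 16
Reactants: 25 bis(triethylsilyl) ether (C3 α-OSiEt3; C5 α-CH2OSiEt3)
Product: 26 primary alcohol (C3 α-OSiEt3; C5 α-CH2OH; C6 β-2-methylallyl)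
Conditions: pyridinium p-toluenesulfonate (cat.), MeOH/CH2Cl2, 0 °C
Reagents that add atoms: none
Why: Acid-catalysed methanolysis removes a primary triethylsilyl ether much faster than a tertiary one, and aryl silyl ethers are stable to mild acid.

Step 17
Reactants: 26 primary alcohol (C3 α-OSiEt3; C5 α-CH2OH; C6 β-2-methylallyl)
Product: 28 alkyldiphenylsulfonium triflate (C5 α-CH2SPh2 cation; C6 β-2-methylallyl), via primary triflate 27 (not isolated)
Conditions: Tf2O, 2,6-di-tert-butyl-4-methylpyridine, CH2Cl2, −78 °C; then Ph2S (10 equiv), −78 °C → rt
Reagents that add atoms: trifluoromethanesulfonic anhydride, O=S(=O)(OS(=O)(=O)C(F)(F)F)C(F)(F)F; diphenyl sulfide, c1ccc(Sc2ccccc2)cc1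
Why: Triflation of the primary alcohol and SN2 displacement by the weakly nucleophilic sulfide in large excess is the standard entry to alkyldiphenylsulfonium salts. The hindered base buffers the acid, and the C3 silyl ether guards against ether formation.

Step 18
Reactants: 28 alkyldiphenylsulfonium triflate (C5 α-CH2SPh2 cation; C6 β-2-methylallyl)
Product: 29 keto sulfonium triflate (C5 α-CH2SPh2 cation; C6 β-CH2C(O)CH3; C3 α-OSiEt3; C1 α-aroyloxy)
Conditions: O3, pyridine (3 equiv), CH2Cl2, −78 °C
Reagents that add atoms: ozone, [O-][O+]=O
Why: Ozonolysis of the 1,1-disubstituted alkene in the presence of pyridine gives the methyl ketone directly, without a nucleophilic reductant that could dealkylate the sulfonium salt. The cationic sulfur and the ester-deactivated arene should react far more slowly with ozone than the alkene.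

Step 19
Reactants: 29 keto sulfonium triflate (C5 α-CH2SPh2 cation; C6 β-CH2C(O)CH3; C3 α-OSiEt3; C1 α-aroyloxy)
Product: 32 bis-silyl ether of the target (C8–C9 α-epoxide; C3 α-OSiEt3; phenol as tert-butyldimethylsilyl ether), via sulfonium ylide 30 (not isolated), via betaine 31 (not isolated)
Conditions: KN(SiMe3)2 (1.05 equiv), THF, −78 → −30 °C
Reagents that add atoms: none
Why: Proposed new method: The amide base should remove a proton from C9, the only carbon next to sulfur that bears hydrogen and the most acidic site, to give ylide 30. The ylide carbon adds to the C8 carbonyl of the acetonyl arm in a 5-exo-trig closure that forms C8–C9 and the cyclopentane, giving betaine 31. The C8 alkoxide then displaces diphenyl sulfide from C9 in a 3-exo-tet closure with inversion, which forms the oxirane. The closest known reaction type is the Corey–Chaykovsky epoxidation in its intramolecular form (epoxy-annulation of a keto sulfonium salt), which has not been used to close a ring onto a substituted carbocycle with control of two new stereocentres. C9 is controlled by the C5 stereocentre: the bulky diphenylsulfonio group should take the β position, trans to the C5–C4 bond, so that inversion leaves the oxygen α, cis to C4. C8 is controlled by the ring: only the betaine with the alkoxide trans to sulfur can reach the backside of C9, so the oxygen is α and the methyl β. The step needs ylide formation to win over enolisation and elimination; the higher acidity of the sulfonium α-protons, the low temperature and the lack of α-hydrogens on the phenyl groups should secure this. The C3 silyl ether removes the alkoxide that would attack C9 or the ester, and the trans arms at C5 and C6 hold the ylide within reach of the ketone.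

Step 20
Reactants: 32 bis-silyl ether of the target (C8–C9 α-epoxide; C3 α-OSiEt3; phenol as tert-butyldimethylsilyl ether)
Product: 33 target CNP0106636.1
Conditions: Bu4NF, AcOH (1:1), THF, 0 °C → rt
Reagents that add atoms: none
Why: Fluoride cleaves both silyl ethers; acetic acid keeps the medium near neutral so that the epoxide and the ester survive and no acyl shift to the C3 oxygen occurs.

## Compound list

1 | (2S)-but-3-yn-2-ol | C[C@H](O)C#C | starting material
2 | 3-chloro-2-methylprop-1-ene | C=C(C)CCl | starting material
3 | (2S)-6-methylhept-6-en-3-yn-2-ol | C[C@H](O)C#CCC(C)=C | intermediate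
4 | (2S,3E)-6-methylhepta-3,6-dien-2-ol | C[C@H](O)/C=C/CC(C)=C | intermediate
5 | 3-methylbutanoyl chloride | CC(C)CC(=O)Cl | starting material
6 | (2S,3E)-6-methylhepta-3,6-dien-2-yl 3-methylbutanoate | C[C@H](OC(=O)CC(C)C)/C=C/CC(C)=C | intermediate
7 | silyl ketene acetal of 6, isopropyl cis to OSiMe3 (Z) | CC(C)/C=C(\O[Si](C)(C)C)O[C@@H](C)/C=C/CC(C)=C | intermediate (not isolated)
8 | trimethylsilyl (2S,3R,4E)-3-(2-methylprop-2-en-1-yl)-2-(propan-2-yl)hex-4-enoate | C/C=C/[C@@H](CC(C)=C)[C@@H](C(=O)O[Si](C)(C)C)C(C)C | intermediate (not isolated)
9 | (2S,3R,4E)-3-(2-methylprop-2-en-1-yl)-2-(propan-2-yl)hex-4-enoic acid | C/C=C/[C@@H](CC(C)=C)[C@@H](C(=O)O)C(C)C | intermediate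
10 | (3S,4R,5E)-4-(2-methylprop-2-en-1-yl)-3-(propan-2-yl)hept-5-en-2-one | C/C=C/[C@@H](CC(C)=C)[C@@H](C(C)=O)C(C)C | intermediate
11 | prop-2-enal | C=CC=O | starting material
12 | (6S,7R,8E)-3-hydroxy-7-(2-methylprop-2-en-1-yl)-6-(propan-2-yl)deca-1,8-dien-5-one, both C3 epimers | C/C=C/[C@@H](CC(C)=C)[C@@H](C(=O)CC(O)C=C)C(C)C | intermediate
13 | cyclohept-4-enone: C1 ketone, C3 OH (both epimers), C6 β-2-methylallyl, C10 α-isopropyl | O=C1CC(O)C=C[C@@H](CC(C)=C)[C@@H]1C(C)C | intermediate
14 | cyclohept-4-ene-1,3-diol: C1 α-OH, C3 OH (both epimers), C6 β-2-methylallyl, C10 α-isopropyl | O[C@@H]1CC(O)C=C[C@@H](CC(C)=C)[C@@H]1C(C)C | intermediate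
15 | hydroxy enone: C1 α-OH, C3 ketone, C4=C5, C6 β-2-methylallyl, C10 α-isopropyl | O[C@@H]1CC(=O)C=C[C@@H](CC(C)=C)[C@@H]1C(C)C | intermediate
16 | alkoxysilane adduct: C5 α-CH2SiMe2(OiPr) | O[C@@H]1CC(=O)C[C@H](C[Si](C)(C)OC(C)C)[C@@H](CC(C)=C)[C@@H]1C(C)C | intermediate (not isolated)
17 | dihydroxy ketone: C1 α-OH, C3 ketone, C5 α-CH2OH, C6 β-2-methylallyl, C10 α-isopropyl | O[C@@H]1CC(=O)C[C@H](CO)[C@@H](CC(C)=C)[C@@H]1C(C)C | intermediate
18 | triol: C1 α-OH, C3 α-OH/β-CH3, C5 α-CH2OH, C6 β-2-methylallyl, C10 α-isopropyl | O[C@@H]1C[C@](C)(O)C[C@H](CO)[C@@H](CC(C)=C)[C@@H]1C(C)C | intermediate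
19 | C9 triethylsilyl ether of 18 | O[C@@H]1C[C@](C)(O)C[C@H](CO[Si](CC)(CC)CC)[C@@H](CC(C)=C)[C@@H]1C(C)C | intermediate
20 | 3-hydroxy-4-methoxybenzoic acid (isovanillic acid) | COc1ccc(C(=O)O)cc1O | starting material
21 | tert-butyldimethylsilyl 3-[(tert-butyldimethylsilyl)oxy]-4-methoxybenzoate | COc1ccc(C(=O)O[Si](C)(C)C(C)(C)C)cc1O[Si](C)(C)C(C)(C)C | intermediate (not isolated)
22 | 3-[(tert-butyldimethylsilyl)oxy]-4-methoxybenzoic acid | COc1ccc(C(=O)O)cc1O[Si](C)(C)C(C)(C)C | intermediate
23 | 3-[(tert-butyldimethylsilyl)oxy]-4-methoxybenzoyl chloride | COc1ccc(C(=O)Cl)cc1O[Si](C)(C)C(C)(C)C | intermediate (not isolated)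
24 | C1 ester: C1 α-aroyloxy, C3 α-OH, C5 α-CH2OSiEt3, C6 β-2-methylallyl, C10 α-isopropyl | COc1ccc(C(=O)O[C@@H]2C[C@](C)(O)C[C@H](CO[Si](CC)(CC)CC)[C@@H](CC(C)=C)[C@@H]2C(C)C)cc1O[Si](C)(C)C(C)(C)C | intermediate
25 | bis(triethylsilyl) ether of the C1 ester (C3 and C9 oxygens) | COc1ccc(C(=O)O[C@@H]2C[C@](C)(O[Si](CC)(CC)CC)C[C@H](CO[Si](CC)(CC)CC)[C@@H](CC(C)=C)[C@@H]2C(C)C)cc1O[Si](C)(C)C(C)(C)C | intermediate
26 | primary alcohol: C3 α-OSiEt3, C5 α-CH2OH | COc1ccc(C(=O)O[C@@H]2C[C@](C)(O[Si](CC)(CC)CC)C[C@H](CO)[C@@H](CC(C)=C)[C@@H]2C(C)C)cc1O[Si](C)(C)C(C)(C)C | intermediate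
27 | primary triflate of 26 | COc1ccc(C(=O)O[C@@H]2C[C@](C)(O[Si](CC)(CC)CC)C[C@H](COS(=O)(=O)C(F)(F)F)[C@@H](CC(C)=C)[C@@H]2C(C)C)cc1O[Si](C)(C)C(C)(C)C | intermediate (not isolated)
28 | alkyldiphenylsulfonium triflate with C6 2-methylallyl arm | COc1ccc(C(=O)O[C@@H]2C[C@](C)(O[Si](CC)(CC)CC)C[C@H](C[S+](c3ccccc3)c3ccccc3)[C@@H](CC(C)=C)[C@@H]2C(C)C)cc1O[Si](C)(C)C(C)(C)C.[O-]S(=O)(=O)C(F)(F)F | intermediate
29 | keto sulfonium triflate (key-step substrate): C5 α-CH2SPh2 cation, C6 β-acetonyl, C3 α-OSiEt3, C1 α-aroyloxy | COc1ccc(C(=O)O[C@@H]2C[C@](C)(O[Si](CC)(CC)CC)C[C@H](C[S+](c3ccccc3)c3ccccc3)[C@@H](CC(C)=O)[C@@H]2C(C)C)cc1O[Si](C)(C)C(C)(C)C.[O-]S(=O)(=O)C(F)(F)F | intermediate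
30 | sulfonium ylide at C9 | COc1ccc(C(=O)O[C@@H]2C[C@](C)(O[Si](CC)(CC)CC)C[C@H]([CH-][S+](c3ccccc3)c3ccccc3)[C@@H](CC(C)=O)[C@@H]2C(C)C)cc1O[Si](C)(C)C(C)(C)C | intermediate (not isolated)
31 | betaine: C8 α-alkoxide/β-CH3, C9 β-SPh2 cation | COc1ccc(C(=O)O[C@@H]2C[C@](C)(O[Si](CC)(CC)CC)C[C@H]3[C@@H](C[C@@](C)([O-])[C@@H]3[S+](c4ccccc4)c4ccccc4)[C@@H]2C(C)C)cc1O[Si](C)(C)C(C)(C)C | intermediate (not isolated)
32 | target as C3 triethylsilyl and phenolic tert-butyldimethylsilyl ether (key-step product) | COc1ccc(C(=O)O[C@@H]2C[C@](C)(O[Si](CC)(CC)CC)C[C@H]3[C@@H](C[C@@]4(C)O[C@@H]34)[C@@H]2C(C)C)cc1O[Si](C)(C)C(C)(C)C | intermediate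
33 | CNP0106636.1 (1R,3R,5S,6R,8R,9S,10S in the numbering used here) | COc1ccc(C(=O)O[C@@H]2C[C@](C)(O)C[C@H]3[C@@H](C[C@@]4(C)O[C@@H]34)[C@@H]2C(C)C)cc1O | target

## Step count and least certain steps

Total: 20 steps. Longest linear sequence: 19 steps (steps 1–12 and 14–20); step 13 prepares the acid side-piece.

Step 19 (key step, proposed new method). The most likely failures are as follows:
- Deprotonation at the ketone α-positions in competition with ylide formation, followed by intramolecular C- or O-alkylation by the sulfonium group.
- Base-induced elimination of diphenyl sulfide across C5–C9.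
- Ring closure through a betaine whose oxygen is syn to sulfur, which cannot form the oxirane.
- Ring closure with sulfur on the C4 side, which gives the epimeric epoxide.

The fallback uses known chemistry, sets out from 26 and returns at 32. The primary alcohol is oxidised with Dess–Martin periodinane to the C9 aldehyde F1, which is methylenated with Ph3P=CH2 to the C5 vinyl compound F2. Ring-closing metathesis with the second-generation Grubbs catalyst closes the trisubstituted cyclopentene F3 (C8=C9) with loss of ethene. Epoxidation with dimethyldioxirane then gives 32 if the reagent prefers the α face. If it prefers the β face, N-bromosuccinimide in aqueous THF should give the bromohydrin F4 (C8 α-OH; C9 β-Br) through the same facial preference, and K2CO3 closes it to 32 with the oxygen on the opposite, α face.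

Step 4. Incomplete control of the ketene acetal geometry in the presence of DMPU would erode the configuration at C10, and a boat transition state would erode the same centre. The fallback moves the geometric information from the enolate to the alkene. It sets out from 2 and 5 and returns at 9. The enantiomeric alkynol (2R)-but-3-yn-2-ol F5 is coupled with 2 as in step 1 to give (2R)-6-methylhept-6-en-3-yn-2-ol F6. Semi-hydrogenation over Pd/CaCO3 poisoned with Pb(OAc)2 and quinoline gives (2R,3Z)-6-methylhepta-3,6-dien-2-ol F7, which is acylated with 5 to (2R,3Z)-6-methylhepta-3,6-dien-2-yl 3-methylbutanoate F8. Enolisation with LiN(iPr)2 in THF alone, which reliably gives the ketene acetal with isopropyl trans to the silyloxy group, and rearrangement through the mirror-image chair should lead to the same silyl ester 8 and acid 9.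

Step 11. Addition of the methyl group from the α face, for example by delivery from a magnesium alkoxide aggregate, would give the C3 epimer. The fallback sets out from 17 and returns at 18. Wittig methylenation with Ph3P=CH2 gives the exocyclic C3 methylene compound F9. Epoxidation directed by the homoallylic C1 hydroxyl (VO(acac)2, t-BuOOH) places the oxygen on the α face and gives the spiro-epoxide F10; the remote 2-methylallyl alkene has no directing group and should not react. Opening at the CH2 terminus with LiBHEt3 gives 18.

Step 17. Displacement of the β-branched primary triflate by the weak sulfur nucleophile may be slow, so that participation of the C3 silyl ether oxygen or of the 2-methylallyl alkene, or decomposition of the triflate, takes over. The fallback forms the C–S bond with a strong sulfur nucleophile; it sets out from 26 and returns at 28. Treatment with PhSSPh and PBu3 gives the C9 phenyl sulfide F11, which is S-phenylated with diphenyliodonium triflate and Cu(OAc)2 (cat.) in 1,2-dichloroethane at 80 °C.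

## Further compounds

F1 | step 19 | C9 aldehyde (C5 α-CHO; C6 β-2-methylallyl; C3 α-OSiEt3) | COc1ccc(C(=O)O[C@@H]2C[C@](C)(O[Si](CC)(CC)CC)C[C@H](C=O)[C@@H](CC(C)=C)[C@@H]2C(C)C)cc1O[Si](C)(C)C(C)(C)C
F2 | step 19 | C5 vinyl compound (C5 α-vinyl; C6 β-2-methylallyl) | COc1ccc(C(=O)O[C@@H]2C[C@](C)(O[Si](CC)(CC)CC)C[C@H](C=C)[C@@H](CC(C)=C)[C@@H]2C(C)C)cc1O[Si](C)(C)C(C)(C)C
F3 | step 19 | trans-fused cyclopentene with C8=C9 alkene | COc1ccc(C(=O)O[C@@H]2C[C@](C)(O[Si](CC)(CC)CC)C[C@H]3[C@@H](CC(C)=C3)[C@@H]2C(C)C)cc1O[Si](C)(C)C(C)(C)C
F4 | step 19 | bromohydrin (C8 α-OH, β-CH3; C9 β-Br) | COc1ccc(C(=O)O[C@@H]2C[C@](C)(O[Si](CC)(CC)CC)C[C@H]3[C@@H](C[C@@](C)(O)[C@@H]3Br)[C@@H]2C(C)C)cc1O[Si](C)(C)C(C)(C)C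
F5 | step 4 | (2R)-but-3-yn-2-ol | C[C@@H](O)C#C
F6 | step 4 | (2R)-6-methylhept-6-en-3-yn-2-ol | C[C@@H](O)C#CCC(C)=C
F7 | step 4 | (2R,3Z)-6-methylhepta-3,6-dien-2-ol | C[C@@H](O)/C=C\CC(C)=C
F8 | step 4 | (2R,3Z)-6-methylhepta-3,6-dien-2-yl 3-methylbutanoate | C[C@@H](OC(=O)CC(C)C)/C=C\CC(C)=C
F9 | step 11 | exocyclic C3 methylene compound (C1 α-OH; C5 α-CH2OH) | O[C@@H]1CC(=C)C[C@H](CO)[C@@H](CC(C)=C)[C@@H]1C(C)C
F10 | step 11 | C3 spiro-epoxide with oxygen α | O[C@@H]1C[C@@]2(CO2)C[C@H](CO)[C@@H](CC(C)=C)[C@@H]1C(C)C
F11 | step 17 | C9 phenyl sulfide | COc1ccc(C(=O)O[C@@H]2C[C@](C)(O[Si](CC)(CC)CC)C[C@H](CSc3ccccc3)[C@@H](CC(C)=C)[C@@H]2C(C)C)cc1O[Si](C)(C)C(C)(C)C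
A1 | alternative 1 | trans-fused hydroazulen-9-one with C1 hydroxyl trans to C10 isopropenyl and C3 triethylsilyl ether | O[C@H]1C[C@](C)(O[Si](CC)(CC)CC)C[C@H]2[C@@H](CCC2=O)[C@@H]1C(C)=C
A2 | alternative 1 | cyclopentanone aldehyde with C6 2-methylprop-1-enyl group | O=CC[C@](C)(O[Si](CC)(CC)CC)C[C@H]1[C@H](C=C(C)C)CCC1=O
A3 | alternative 2 | 4-isopropyl-5-methoxy-2,7-dimethyl-3,8a-dihydro-2H-azulen-1-one | COC1=CC(C)=C[C@H]2C(C[C@H](C)C2=O)=C1C(C)C
A4 | alternative 2 | 1-diazo-4-(2-isopropyl-3-methoxy-5-methylphenyl)-3-methylbutan-2-one | COc1cc(C)cc(C[C@H](C)C(=O)C=[N+]=[N-])c1C(C)C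
A5 | alternative 3 | trans-fused hydroazulene-3,9-dione with C1 tert-butyldimethylsilyl ether | CC(C)(C)[Si](C)(C)O[C@@H]1CC(=O)C[C@H]2[C@@H](C[C@H](C)C2=O)[C@@H]1C(C)C
A6 | alternative 3 | cyclohept-2-enone with C6 2-methyl-3-oxopropyl arm | CC(C)(C)[Si](C)(C)O[C@@H]1CC(=O)C=C[C@@H](C[C@H](C)C=O)[C@@H]1C(C)C
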